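**Amounts charged.** The flask holds L with small fractions of X and D on it, beside two earlier runs that differ from it in their amount of D.

| flask | L | X | D | remark | time |
|---|---|---|---|---|---|
| spring | 0.93 M | 0.0186 M | 0.22 mol% | run made earlier |  |
| dawn | 0.93 M | 0.0186 M | 0.49 mol% | run made earlier |  |
| flask | 0.93 M | 0.0186 M | 0.33 mol% |  | 20 min |

- spring (time / min: Q / %, L / %): 5.00: 7.1, 90.8; 10.0: 12.4, 86.2; 15.0: 14.6, 82.3; 20.0: 17.8, 79.8; 25.0: 19.5, 78.1
- dawn (time / min: Q / %, L / %): 2.00: 5.1, 93.4; 6.00: 12.1, 85.9; 12.0: 20.5, 77.1; 15.0: 21.9, 75.7; 25.0: 28.9, 69.9

(readings scatter by 0.5 percentage points)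

- average number of monomer units in a chain (living and dead chains, two that joined counted as one) at 20 min
- part of the L that has reacted at 20 min

- the average divides the monomer in chains by the number of chains, living and dead together; two radicals that join make one chain
- the earlier runs were read with a standard deviation of 0.5 percentage points
- the earlier runs do not show the number of chains; that part of a forecast is a guess

**Main step.** Take first L passing into Q under D. At 25.0 min the Q reading of dawn stands 1.48 times that of spring, and the root of their D loadings stands at 1.49, so within their scatter these two readings go with the root of the loading. This reckoning therefore carries the root yield: Q at a fixed time divided by the root of D's fraction of the L charged, with L and X held as charged here. The spring reading at 20.0 min makes it 3.79, which gives the flask a Q of 21.8%.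

**Side step.** Now add X. In dawn, L and Q fall short of the charge by 1.50% at 2.00 min and 1.20% at 25.0 min, and X is 2.00% of the L charged. The shortfall does not grow within the scatter, so this reckoning takes the X share as L used early, adds it to Q, and puts c at 23.8%.

**Fading rate.** Spring gains 5.3 percentage points of Q between its first two readings but 1.7 points between its last two. The yield is read at the asked time, so this drift already stands inside it, provided it runs alike at each loading. The readings show no chain count, so this reckoning gives no dp.

**The forecast.** It puts c at 23.8% (22.3% to 25.3%) and dp at 105 (45 to 220), with the remark “Chains are a guess”.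

**The result.** The flask gives dp 70.5 and c 23.4%, with Q at 21.4% against the root yield's 21.8%.

    L + G → Q + G, rate k1*[G]*[L] (k = 617 M⁻¹ s⁻¹)
    L + E → G + Q (k = 84400 M⁻¹ s⁻¹)
    2 G → J (k = 2.00 × 10⁷ M⁻¹ s⁻¹)
    X + L → Z (k = 0.0542 M⁻¹ s⁻¹)
    D → 2 E (k = 0.00209 s⁻¹)

**Chain count.** The forecast and the flask part on chains: the forecast's dp stands 1.49 times the flask's, and in the flask J stands at 0.303% of the L charged. The wearing away of D and of X together raises dp: the flask reaches 42.2 without the first and 48.5 without the second, against 70.5 as it runs.

**Second flask.** At 0.083 mol% of D, the root yield gives Q 10.9% and, with the X share, c 12.9%. That neighbour gives Q 11.2% and c 13.2%.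

(The earlier runs and the new flask are simulated for an exercise, noise included.)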